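4 questions stand on this flask, and one ratio carries the reckoning.

    catalyst intermediate B + capture agent → trapped intermediate (k1 = 6.6 M⁻¹ min⁻¹)
    partner + free catalyst → catalyst intermediate A (k2 = 27 M⁻¹ min⁻¹)
    catalyst intermediate B → free catalyst + product (k3 = 4.4 min⁻¹)
    solid reagent ⇌ partner, rate k4*(cs4 - [partner]) while solid is left; crystals form when [partner] > cs4 (cs4 = 15 mM, k4 = 0.011 min⁻¹)
    free catalyst → spent catalyst (k5 = 3.7 × 10⁻⁶ min⁻¹)
    substrate + catalyst intermediate A → catalyst intermediate B (k6 = 23 M⁻¹ min⁻¹)

substrate 0.10 M; solid reagent 0.0950 M; capture agent 0.100 M; free catalyst 1.1 mM; time 6.0 h

- birch: doubling the solubility in step 4, all else as stated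
- larch: doubling the amount of free catalyst, all else as stated
- alder: doubling the dissolution coefficient of step 4, all else as stated

- given per volume of solution although it is solid: solid reagent
- at the start none of the solid reagent is in solution
- run time (flask): 6.0 h

* product at 6.0 h, in percent of the substrate charged
* concentration of partner in solution at 1.5 h, in percent of saturation
* the change that raises the amount of product at 6.0 h, in percent of the substrate charged most ("none" if none brings more than 2 percentage points) (birch / larch / alder / none)
* amount of product at 6.0 h, in percent of the substrate charged, after birch

1. Draw the partner first. It starts at zero and rises at 0.165 mM min⁻¹, and free catalyst as charged takes it up with a half-life of 0.39 h. Set dissolving equal to uptake, with the whole catalyst charge free: the curve bends towards a shelf at 4.05 mM, or 27.0% of saturation. My reckoning of the partner at 1.5 h goes no further.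

2. Go to the fork at catalyst intermediate B. Capture is pseudo-first-order at 0.660 min⁻¹, and release runs faster at 4.4 min⁻¹. Divide them: 6.67 is the turnover number, the product one catalyst makes on average before capture.

3. Draw the product. On the shelf, with the catalyst charge still free, its slope is 0.105 mM min⁻¹. Each pass through catalyst intermediate B ends in capture for 13.0% of the catalyst passing, so I reckon the catalyst lasts about 70.0 min, less than the run. Put the knee there.

4. Find the level: turnover number times catalyst over substrate gives 7.33%, less than the charges allow. Go round once more: trapping lowers the capture agent, on average by half the catalyst charge. The turnover number becomes 6.70 and the level 7.37%.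

5. Choose. Neither solubility nor dissolving coefficient stands in that level, so commit to 7.37% after birch. Larch doubles the catalyst, towards 14.7%, so pick larch.

The forecast gives 7.4%, 38%, larch and 7.4%. Its ground: “yield therefore scales with the catalyst charge”. The 38% is its own figure, above my shelf.

The flask gives 7.37%, 38.8%, larch with a gain of 7.4 percentage points, and 7.37% after birch. At 6.00 h trapped intermediate holds >99.9% of the catalyst charged. Product per catalyst charged reads 6.70, beside a turnover number of 6.70. Now take the neighbour with 0.040 M of substrate, the other charges and the time held: the turnover number times the catalyst over that substrate gives 18.4% of its charge. That neighbour ends with 18.4% product and 79% of its substrate left.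

The numbers stand for no real mixture, and the outcome is calculated.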